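Readings and results are calculated for an exercise.

Follow one molecule of coupling partner, the limiting reagent of the coupling, to its fork: it meets substrate and becomes target, or it leaves by a second exit. Alpha shows that exit, since target stops near 33.9 % with 16.3 % of the substrate present, though the partner charged could carry 90.0 %.

| setting | alpha | gamma | theta | Friday's | Saturday's | Thursday's |
|---|---|---|---|---|---|---|
| substrate | 0.50 M | 0.50 M | 0.50 M | 0.50 M | 0.50 M (fed, over 30 min) | 0.50 M |
| coupling partner | 0.45 M | 0.45 M | 0.45 M | 0.450 M | 0.450 M | 0.450 M (fed, over 30 min) |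
| rival reagent | 0.75 M | 1 M | 1.7 M | 0.750 M | 0.750 M | 0.750 M |
| protic impurity | 0.050 M | 0.050 M | 0.050 M | 0.0500 M | 0.0500 M | 0.0500 M |
| remark | run made earlier | run made earlier | run made earlier | everything together at the start | all else is in the flask from the start; the feed brings no volume worth counting | all else is in the flask from the start; the feed brings no volume worth counting |
| time |  |  |  | 80 min | 80 min | 80 min |

| run | time / min | target / % | side product / % | substrate / % |
|---|---|---|---|---|
| alpha | 6.00 | 22.6 | 15.1 | 62.2 |
| alpha | 15.0 | 31.2 | 28.4 | 40.9 |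
| alpha | 20.0 | 32.6 | 33.6 | 33.3 |
| alpha | 30.0 | 33.8 | 41.0 | 26.1 |
| alpha | 40.0 | 33.4 | 45.6 | 20.0 |
| alpha | 50.0 | 33.9 | 51.0 | 16.3 |
| gamma | 2.50 | 13.7 | 10.5 | 77.2 |
| gamma | 8.00 | 24.9 | 24.4 | 50.1 |
| gamma | 15.0 | 29.2 | 36.1 | 34.5 |
| gamma | 20.0 | 30.6 | 42.1 | 27.2 |
| gamma | 30.0 | 31.8 | 49.6 | 19.3 |
| gamma | 40.0 | 31.8 | 54.9 | 13.5 |
| gamma | 50.0 | 32.1 | 58.5 | 9.4 |
| theta | 6.00 | 20.9 | 31.6 | 47.3 |
| theta | 15.0 | 26.8 | 51.6 | 21.0 |
| theta | 20.0 | 27.6 | 58.1 | 14.4 |
| theta | 30.0 | 28.3 | 64.0 | 6.9 |
| theta | 40.0 | 28.4 | 67.7 | 3.5 |
| theta | 50.0 | 28.2 | 69.7 | 1.5 |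

(each reading ± 0.3 percentage points)

1. the flask with the highest share of target in target plus side product ("all alike" if they lie within 1.5 percentage points) (Friday's / Saturday's / Thursday's / all alike)
2. share of target in target plus side product at the end, Friday's
3. share of target in target plus side product at the end, Saturday's
4. share of target in target plus side product at the end, Thursday's



Let Y be the fraction of charged partner ending as target, and S the substrate a partner typically meets. If coupling scales with S and the exit does not, Y = S/(S + K), where K is the even-odds substrate concentration. Take S at 6.00 min, when alpha's target stands at 66.7 % of its last reading; gamma's S is interpolated.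

Last target; Y; S; K:

- alpha: 33.9 %; 37.7 %; 0.311 M; 0.515 M
- gamma: 32.1 %; 35.7 %; 0.300 M; 0.541 M
- theta: 28.2 %; 31.3 %; 0.236 M; 0.518 M

Read down the rows: as rival reagent rises from 0.75 M to 1.7 M, Y and S fall together, yet K holds, averaging 0.525 M. So in alpha, gamma and theta the fall in Y goes with the fall in S.

Alpha's last readings sum to 101 %, so the substrate gone from alpha stands as target or side product. My reckoning is for target, not the share. Friday's has alpha's charges, so I put its target near 33.9 %. Saturday's feed has delivered 0.100 M by 6.00 min; taking that as S, I estimate Y at 16.0 % and target at 14.4 %. Thursday's average partner arrives at mid-feed; borrowing alpha's substrate at that time, 0.204 M, as S, I estimate Y at 28.1 % and target at 25.2 %. In this estimate Friday's target stands above Thursday's, and Thursday's above Saturday's.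

The forecast picks Friday's, with shares of 37.2 % (36 % to 38.5 %) for Friday's, 18.5 % (15 % to 23 %) for Saturday's and 27 % (23 % to 32 %) for Thursday's: “Both feeds hurt; all-at-once wins.”

The flasks give Friday's as the best, with shares of 37.1 % for Friday's, 17.7 % for Saturday's and 28.2 % for Thursday's.

    substrate + coupling partner → target (k = 0.160 M⁻¹ min⁻¹)
    coupling partner → decomposed reagent (k = 0.0840 min⁻¹)
    rival reagent + protic impurity → quenched reagent (k = 2.80 M⁻¹ min⁻¹)
    substrate + rival reagent → side product (k = 0.0490 M⁻¹ min⁻¹)

The largest single effect on Saturday's gap to Friday's is the loss of coupling partner to decomposed reagent: without that step, the gap moves from 19 percentage points to −0.19 points. Saturday's target of 14.2 % means Y = 15.8 %, the chance of a partner meeting 0.0987 M of substrate, which the feed delivers by 5.92 min. For the neighbour of Friday's charged with 2.0 M of substrate, take that charge as S: Y is 79.2 %, giving target at 17.8 % of its substrate, and that flask holds 17.1 %.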